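**Plan**

- Retrosynthesis cuts, in this order: the exocyclic C2–NH2 bond of the aminoimidazoline (back to a cyclic urea), the indole C2–Br bond, the indole bonds N1–C2 and C3–C3a (Fischer, back to an aldehyde and 4-bromophenylhydrazine), and last N1–C2 and C4–N3 of the diaza ring (back to a vinylaziridine and an isocyanate).
- Enabling feature: C4 carries N3 and is bonded to indole C3. If the indole C2=C3 unit is read as a vinyl group to be annulated later, C4 is an allylic amine carbon, and the imidazolidinone ring is the [3+2] adduct of a π-allylpalladium amide with an isocyanate.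
- Forward order: aziridine, then the imidazolidin-2-one ring by palladium cycloaddition, vinyl to CH2CHO, both 4-methoxybenzyl groups off while no indole exists, the indole ring by Fischer synthesis, C2 bromination, and urea-to-guanidine exchange.
- Stereochemistry: the single stereocentre C4 (R) is set in the cycloaddition by the chiral diphosphine acting on equilibrating π-allyl complexes. No later step makes or breaks a bond at C4, and strong acid is used only before the indolylic C4–N3 bond exists.

Key step: step 3

Remark: the (S,S) ligand is written as the enantiomer that should deliver (R)-6; the sense is checked on the first run and the (R,R) ligand is taken instead if it proves opposite.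
Remark: the target is taken as the free base drawn.

**Step 1**
Reactants: 1 butadiene monoepoxide (racemic 2-vinyloxirane); 2 4-methoxybenzylamine
Product: 3 racemic 1-[(4-methoxybenzyl)amino]but-3-en-2-ol
Conditions: 2 (3 equiv), iPrOH/H2O, 70 °C; excess 2 removed by Kugelrohr distillation; crude amino alcohol taken on
Reagents that add atoms: none
Why: SN2 aminolysis of the epoxide under neutral protic conditions, where the amine attacks mainly the unhindered terminal carbon and the excess of amine suppresses double alkylation; any share of opening at the allylic carbon is harmless because Mitsunobu closure in step 2 would lead from it to the same aziridine, and no stereochemistry matters since the aziridine is used as the racemate.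

**Step 2**
Reactants: 3 racemic 1-[(4-methoxybenzyl)amino]but-3-en-2-ol
Product: 4 racemic 1-(4-methoxybenzyl)-2-vinylaziridine
Conditions: PPh3, DIAD, THF, 0 °C to rt; chromatography on basic alumina
Reagents that add atoms: none
Why: Intramolecular Mitsunobu N-alkylation, in which the alkoxyphosphonium ion formed at the allylic hydroxyl group is displaced by the neighbouring secondary amine in a 3-exo-tet closure.

**Step 3**
Reactants: 4 racemic 1-(4-methoxybenzyl)-2-vinylaziridine; 5 4-methoxybenzyl isocyanate
Product: 6 (R)-1,3-bis(4-methoxybenzyl)-4-vinylimidazolidin-2-one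
Conditions: Pd2(dba)3·CHCl3 (2 mol %), (S,S)-N,N'-bis(2-diphenylphosphinobenzoyl)-1,2-diaminocyclohexane (6 mol %), AcOH (10 mol %), 5 (1.2 equiv), CH2Cl2, rt
Reagents that add atoms: none
Why: The zerovalent palladium–diphosphine complex ionises the strained allylic C–N bond of 4 with inversion to a zwitterionic π-allylpalladium amide, whose nitrogen adds to the isocyanate carbon of 5 (N1–C2) and whose resulting ureate nitrogen then attacks the substituted allyl terminus (C4–N3). The closest known reaction type is the palladium-catalysed dynamic kinetic asymmetric [3+2] cycloaddition of 2-vinylaziridines with isocyanates, a Tsuji–Trost allylic amination run intramolecularly. The imidazolidinone ring closes in a 5-exo mode onto the π-allyl unit, the alternative attack at the unsubstituted terminus being a 7-endo closure. The C4 stereocentre is controlled by the chiral ligand, because the two diastereomeric π-allyl complexes formed from racemic 4 interconvert by η3–η1–η3 isomerisation at the CH2 terminus faster than they cyclise, and acetic acid, by reversibly protonating the ureate, slows the closure enough for this equilibration to be complete. The step needs branched over linear regioselectivity, which the ring size secures, and enantioselection, which the ligand pocket secures; the electron-rich N-benzyl groups keep both nitrogens nucleophilic and are spectators that step 5 removes.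

**Step 4**
Reactants: 6 (R)-1,3-bis(4-methoxybenzyl)-4-vinylimidazolidin-2-one
Product: 8 (R)-4-(2-hydroxyethyl)-1,3-bis(4-methoxybenzyl)imidazolidin-2-one, via B-alkyl-9-BBN adduct 7 (not isolated)
Conditions: 9-BBN, THF, 0 °C to rt; then NaOH, H2O2, H2O, 0 °C to rt
Reagents that add atoms: hydrogen peroxide, OO
Why: Brown hydroboration–oxidation, in which the bulky dialkylborane places boron on the terminal carbon of the monosubstituted alkene and alkaline peroxide replaces boron by hydroxyl with no bond change at C4.

**Step 5**
Reactants: 8 (R)-4-(2-hydroxyethyl)-1,3-bis(4-methoxybenzyl)imidazolidin-2-one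
Product: 10 (R)-4-(2-hydroxyethyl)imidazolidin-2-one, via trifluoroacetate ester 9 (not isolated)
Conditions: TFA, 1,3,5-trimethoxybenzene (6 equiv), 70 °C; evaporate; then K2CO3 (cat.), MeOH, rt
Reagents that add atoms: none
Why: Acidolytic N-debenzylation, in which the O-protonated urea loses each 4-methoxybenzyl cation to the arene scavenger by Friedel–Crafts alkylation; the forcing step is placed here because the molecule has neither alkene nor indole and C4 cannot ionise, and the trifluoroacetate formed at the alcohol is removed by transesterification with methanol.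

**Step 6**
Reactants: 10 (R)-4-(2-hydroxyethyl)imidazolidin-2-one
Product: 11 (R)-2-(2-oxoimidazolidin-4-yl)acetaldehyde
Conditions: 2-iodoxybenzoic acid (IBX, 1.5 equiv), MeCN, 70 °C; filter, concentrate; used at once without purification
Reagents that add atoms: none
Why: Oxidation of a primary alcohol by IBX under neutral conditions stops at the aldehyde, needs only a filtration as work-up, which suits this water-soluble product, and leaves the non-enolisable β-stereocentre untouched.

**Step 7**
Reactants: 11 (R)-2-(2-oxoimidazolidin-4-yl)acetaldehyde; 12 4-bromophenylhydrazine hydrochloride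
Product: 14 (R)-4-(5-bromo-1H-indol-3-yl)imidazolidin-2-one, via arylhydrazone 13 (not isolated)
Conditions: NaOAc, EtOH, rt; then AcOH, 100 °C
Reagents that add atoms: none
Why: Fischer indole synthesis, in which the arylhydrazone tautomerises to the ene-hydrazine at its only α-CH2, the [3,3]-sigmatropic shift forms C3–C3a, and ring closure with loss of ammonia gives the indole, the para bromine allowing only the 5-bromo isomer; buffered acetic acid is chosen as an acid too weak to ionise the new indolylic C4–N3 bond, so C4 should keep its configuration.

**Step 8**
Reactants: 14 (R)-4-(5-bromo-1H-indol-3-yl)imidazolidin-2-one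
Product: 15 (R)-4-(2,5-dibromo-1H-indol-3-yl)imidazolidin-2-one
Conditions: NBS (1.0 equiv), AcOH, rt, dark
Reagents that add atoms: N-bromosuccinimide, O=C1CCC(=O)N1Br
Why: Electrophilic bromination of a 3-substituted indole, in which bromine is delivered to C3, migrates to C2 and the ring rearomatises by loss of the C2 proton, the 5-bromo substituent deactivating the benzo ring against further substitution.

**Step 9**
Reactants: 15 (R)-4-(2,5-dibromo-1H-indol-3-yl)imidazolidin-2-one
Product: 17 (R)-4-(2,5-dibromo-1H-indol-3-yl)-4,5-dihydro-1H-imidazol-2-amine, via O-ethylisouronium salt 16 (not isolated)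
Conditions: Et3OBF4 (1.2 equiv), CH2Cl2, rt; then NH3 (7 M in MeOH), NH4Cl, 60 °C, sealed tube; then aq NaOH, n-BuOH extraction
Reagents that add atoms: ammonia, N
Why: Urea-to-guanidine exchange, in which O-alkylation of the urea by the trialkyloxonium salt gives an isouronium ion that ammonia attacks at carbon in an addition–elimination with loss of ethanol, the 2-bromoindole being too electron-poor to compete for the alkylating agent and C4 not being involved.

**Compound list**

1 | butadiene monoepoxide (racemic 2-vinyloxirane) | C=CC1CO1 | starting material
2 | 4-methoxybenzylamine | COc1ccc(CN)cc1 | starting material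
3 | racemic 1-[(4-methoxybenzyl)amino]but-3-en-2-ol | C=CC(O)CNCc1ccc(OC)cc1 | intermediate
4 | racemic 1-(4-methoxybenzyl)-2-vinylaziridine | C=CC1CN1Cc1ccc(OC)cc1 | intermediate
5 | 4-methoxybenzyl isocyanate | COc1ccc(CN=C=O)cc1 | starting material
6 | (R)-1,3-bis(4-methoxybenzyl)-4-vinylimidazolidin-2-one | O=C1N(Cc2ccc(OC)cc2)[C@H](C=C)CN1Cc1ccc(OC)cc1 | intermediate
7 | (R)-4-[2-(9-borabicyclo[3.3.1]nonan-9-yl)ethyl]-1,3-bis(4-methoxybenzyl)imidazolidin-2-one | O=C1N(Cc2ccc(OC)cc2)[C@H](CCB2C3CCCC2CCC3)CN1Cc1ccc(OC)cc1 | intermediate (not isolated)
8 | (R)-4-(2-hydroxyethyl)-1,3-bis(4-methoxybenzyl)imidazolidin-2-one | O=C1N(Cc2ccc(OC)cc2)[C@H](CCO)CN1Cc1ccc(OC)cc1 | intermediate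
9 | (R)-2-(2-oxoimidazolidin-4-yl)ethyl trifluoroacetate | O=C1N[C@H](CCOC(=O)C(F)(F)F)CN1 | intermediate (not isolated)
10 | (R)-4-(2-hydroxyethyl)imidazolidin-2-one | O=C1N[C@H](CCO)CN1 | intermediate
11 | (R)-2-(2-oxoimidazolidin-4-yl)acetaldehyde | O=C1N[C@H](CC=O)CN1 | intermediate
12 | 4-bromophenylhydrazine hydrochloride | NNc1ccc(Br)cc1.Cl | starting material
13 | (R)-4-{(E)-2-[2-(4-bromophenyl)hydrazinylidene]ethyl}imidazolidin-2-one | O=C1N[C@H](C/C=N/Nc2ccc(Br)cc2)CN1 | intermediate (not isolated)
14 | (R)-4-(5-bromo-1H-indol-3-yl)imidazolidin-2-one | O=C1N[C@H](c2c[nH]c3ccc(Br)cc23)CN1 | intermediate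
15 | (R)-4-(2,5-dibromo-1H-indol-3-yl)imidazolidin-2-one | O=C1N[C@H](c2c(Br)[nH]c3ccc(Br)cc23)CN1 | intermediate
16 | (R)-4-(2,5-dibromo-1H-indol-3-yl)-2-ethoxy-4,5-dihydro-1H-imidazol-3-ium tetrafluoroborate | CCOC1=[NH+][C@H](c2c(Br)[nH]c3ccc(Br)cc23)CN1.F[B-](F)(F)F | intermediate (not isolated)
17 | (R)-4-(2,5-dibromo-1H-indol-3-yl)-4,5-dihydro-1H-imidazol-2-amine | NC1=N[C@H](c2c(Br)[nH]c3ccc(Br)cc23)CN1 | target

**Step count**

Total: 9 steps. Longest linear sequence: 9 steps (1 to 17); 5 and 12 are bought.

**Steps most likely to fail**

Step 7. The ene-hydrazine may expel the β-ureido nitrogen instead of undergoing the sigmatropic shift, or the acid may reversibly open the indolylic C4–N3 bond once the indole has formed; either process would lower yield or enantiopurity. The fallback sets out from 11 and comes back to the route at 14, and it forms the indole without acid. Aldehyde 11 is heated with 4-bromo-2-iodoaniline, Pd(OAc)2 and DABCO in DMF at 85 °C. Condensation gives the enamine (R)-4-[(E)-2-(4-bromo-2-iodoanilino)vinyl]imidazolidin-2-one F1. Zerovalent palladium formed in the flask inserts into its C–I bond, far faster than into C–Br, and an intramolecular Heck-type cyclisation with loss of hydrogen iodide gives 14.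

Step 8. After attack of bromine at C3, the 3-bromoindolenine may lose the C4 proton instead of passing bromine on to C2, which would scramble or oxidise the stereocentre; over-bromination and hydrolysis to an oxindole are further side processes. The fallback sets out from 14 and comes back at 15, and it replaces electrophilic substitution by C–H metalation. Iridium-catalysed borylation ([Ir(OMe)(cod)]2, 4,4'-di-tert-butyl-2,2'-bipyridine, B2pin2, THF, 60 °C) takes place at C2, the most reactive C–H of an N–H indole, and gives (R)-4-[5-bromo-2-(4,4,5,5-tetramethyl-1,3,2-dioxaborolan-2-yl)-1H-indol-3-yl]imidazolidin-2-one F2. CuBr2 in MeOH/H2O at 80 °C then exchanges boron for bromine and gives 15.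

Step 9. The oxonium salt may alkylate the indole nitrogen or carbon, or the isouronium ion may revert to the urea with traces of water before ammonia adds. The fallback sets out from 15 and comes back at 17, and it activates through sulfur instead of oxygen. Thionation with 2,4-bis(4-methoxyphenyl)-1,3,2,4-dithiadiphosphetane 2,4-disulfide in THF at 65 °C gives (R)-4-(2,5-dibromo-1H-indol-3-yl)imidazolidine-2-thione F3. Methyl iodide in acetone at rt gives (R)-4-(2,5-dibromo-1H-indol-3-yl)-2-(methylsulfanyl)-4,5-dihydro-1H-imidazole hydroiodide F4. Ammonia in methanol at 60 °C displaces methanethiol and, after work-up with aq NaOH, gives 17.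

**Further compounds**

F1 | step 7 | (R)-4-[(E)-2-(4-bromo-2-iodoanilino)vinyl]imidazolidin-2-one | O=C1N[C@H](/C=C/Nc2ccc(Br)cc2I)CN1
F2 | step 8 | (R)-4-[5-bromo-2-(4,4,5,5-tetramethyl-1,3,2-dioxaborolan-2-yl)-1H-indol-3-yl]imidazolidin-2-one | O=C1N[C@H](c2c(B3OC(C)(C)C(C)(C)O3)[nH]c3ccc(Br)cc23)CN1
F3 | step 9 | (R)-4-(2,5-dibromo-1H-indol-3-yl)imidazolidine-2-thione | S=C1N[C@H](c2c(Br)[nH]c3ccc(Br)cc23)CN1
F4 | step 9 | (R)-4-(2,5-dibromo-1H-indol-3-yl)-2-(methylsulfanyl)-4,5-dihydro-1H-imidazole hydroiodide | CSC1=N[C@H](c2c(Br)[nH]c3ccc(Br)cc23)CN1.I
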